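**Retrosynthetic overview**
- Target ⇒ fully acylated 8,9-dehydrothymol triester. The oxirane, the only ring made, is closed in the last step by catalyst-controlled asymmetric oxygen-atom transfer to the 1,1-disubstituted 8,9-alkene, copying the presumed oxygenase epoxidation of an acylated 10-oxy-8,9-dehydrothymol.
- Triester ⇒ free triol by a one-pot, phenoxide-selective tigloylation followed by double isobutyrylation.
- Triol ⇒ 2-bromo-5-(hydroxymethyl)phenol + 2-bromoallyl alcohol by a one-pot Miyaura borylation/Suzuki coupling (aryl–C8 bond).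
- Ring order: the benzene ring is bought; the oxirane is formed last, and that step also sets the single stereocentre (C8, R).

The iron catalyst antipode that furnishes 12 is the one used; its facial sense is checked first on a model, the conversion of α-methylstyrene into (R)-2-methyl-2-phenyloxirane (same spatial sense as the target).

**Step 1**
Reactants: 1 2-bromo-5-(hydroxymethyl)phenol; 2 bis(pinacolato)diboron; 3 2-bromoprop-2-en-1-ol
Product: 5 2-[2-hydroxy-4-(hydroxymethyl)phenyl]prop-2-en-1-ol, via arylboronic pinacol ester 4 (not isolated)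
Conditions: 2 (1.05 equiv), Pd(OAc)2 (2 mol%), XPhos (2-dicyclohexylphosphino-2',4',6'-triisopropylbiphenyl, 4 mol%), KOAc (3 equiv), 1,4-dioxane, 90 °C, 3 h; then 3 (1.3 equiv), 3 M aq. K3PO4 (3 equiv), 80 °C, 4 h
Reagents that add atoms: 2-bromoprop-2-en-1-ol (3), C=C(Br)CO; bis(pinacolato)diboron (2), CC1(C)OB(OC1(C)C)B1OC(C)(C)C(C)(C)O1 (boryl group of 4 only)
Why: Miyaura borylation of the aryl bromide followed in the same flask by Suzuki–Miyaura coupling with the vinyl bromide; the biarylphosphine/zerovalent palladium catalyst tolerates the free phenol and alcohols, 2-bromoallyl alcohol is a standard Suzuki electrophile, and no stereocentre is formed.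

**Step 2**
Reactants: 5 2-[2-hydroxy-4-(hydroxymethyl)phenyl]prop-2-en-1-ol; 6 (E)-2-methylbut-2-enoyl chloride (tigloyl chloride); 7 2-methylpropanoic anhydride (isobutyric anhydride)
Product: 10 2-[3-(isobutyryloxy)prop-1-en-2-yl]-5-[(isobutyryloxy)methyl]phenyl (E)-2-methylbut-2-enoate, via sodium phenoxide 8 (not isolated), via phenol tiglate diol 9 (not isolated)
Conditions: NaH (1.0 equiv), THF, 0 °C, 15 min; 6 (1.0 equiv), −40 → 0 °C, 1 h; then pyridine (5 equiv), DMAP (0.1 equiv), 7 (2.6 equiv), 0 °C → rt, 3 h
Reagents that add atoms: (E)-2-methylbut-2-enoyl chloride (6), C/C=C(\C)C(=O)Cl; 2-methylpropanoic anhydride (7), CC(C)C(=O)OC(=O)C(C)C; sodium hydride, [Na+].[H-] (sodium of 8 only)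
Why: one equivalent of NaH deprotonates only the phenol (pKa about 10), and the phenoxide is O-acylated by the acid chloride far faster than the neutral primary alcohols (chemoselective phenoxide acylation, amine-free so the tigloyl unit neither deconjugates nor isomerises), after which DMAP-catalysed anhydride acylation esterifies the two primary alcohols faster than any acyl migration; no stereocentre is formed.

**Step 3**
Reactants: 10 2-[3-(isobutyryloxy)prop-1-en-2-yl]-5-[(isobutyryloxy)methyl]phenyl (E)-2-methylbut-2-enoate; 11 hydrogen peroxide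
Product: 12 2-[(2R)-2-[(isobutyryloxy)methyl]oxiran-2-yl]-5-[(isobutyryloxy)methyl]phenyl (E)-2-methylbut-2-enoate (CNP0189152.1)
Conditions: Fe(OTf)2(L) (2 mol%; L = C2-symmetric 1,1'-bis[(4-dimethylaminopyridin-2-yl)methyl]-2,2'-bipyrrolidine, the enantiomer that gives (R)-12), N-(1,8-naphthaloyl)isoleucine (3 mol%, the matched enantiomer), 30% aq. H2O2 (1.3 equiv, syringe pump, 30 min), MeCN, −30 °C; Na2S2O3/NaHCO3 quench, Et3N-deactivated silica
Reagents that add atoms: hydrogen peroxide (11), OO
Why: bio-inspired non-heme iron asymmetric epoxidation of an α-substituted styrene, in which the divalent iron aminopyridine complex and the amino acid carboxylate heterolyse H2O2 to an electrophilic iron-oxo oxidant (formally pentavalent iron) that transfers oxygen to one face of the electron-richer 1,1-disubstituted alkene inside the chiral pocket, setting C8 as R under catalyst control, while the electron-poor tiglate alkene and the three esters are left alone at −30 °C under near-neutral conditions.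

**Compound list**
1 | 2-bromo-5-(hydroxymethyl)phenol (4-bromo-3-hydroxybenzyl alcohol) | OCc1ccc(Br)c(O)c1 | starting material
2 | bis(pinacolato)diboron | CC1(C)OB(OC1(C)C)B1OC(C)(C)C(C)(C)O1 | starting material
3 | 2-bromoprop-2-en-1-ol (2-bromoallyl alcohol) | C=C(Br)CO | starting material
4 | 5-(hydroxymethyl)-2-(4,4,5,5-tetramethyl-1,3,2-dioxaborolan-2-yl)phenol | OCc1ccc(B2OC(C)(C)C(C)(C)O2)c(O)c1 | intermediate (not isolated)
5 | 2-[2-hydroxy-4-(hydroxymethyl)phenyl]prop-2-en-1-ol | C=C(CO)c1ccc(CO)cc1O | intermediate
6 | (E)-2-methylbut-2-enoyl chloride (tigloyl chloride) | C/C=C(\C)C(=O)Cl | starting material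
7 | 2-methylpropanoic anhydride (isobutyric anhydride) | CC(C)C(=O)OC(=O)C(C)C | starting material
8 | sodium 5-(hydroxymethyl)-2-(3-hydroxyprop-1-en-2-yl)phenoxide | C=C(CO)c1ccc(CO)cc1[O-].[Na+] | intermediate (not isolated)
9 | 5-(hydroxymethyl)-2-(3-hydroxyprop-1-en-2-yl)phenyl (E)-2-methylbut-2-enoate | C/C=C(\C)C(=O)Oc1cc(CO)ccc1C(=C)CO | intermediate (not isolated)
10 | 2-[3-(isobutyryloxy)prop-1-en-2-yl]-5-[(isobutyryloxy)methyl]phenyl (E)-2-methylbut-2-enoate | C/C=C(\C)C(=O)Oc1cc(COC(=O)C(C)C)ccc1C(=C)COC(=O)C(C)C | intermediate
11 | hydrogen peroxide | OO | starting material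
12 | 2-[(2R)-2-[(isobutyryloxy)methyl]oxiran-2-yl]-5-[(isobutyryloxy)methyl]phenyl (E)-2-methylbut-2-enoate | C/C=C(\C)C(=O)Oc1cc(COC(=O)C(C)C)ccc1[C@]1(COC(=O)C(C)C)CO1 | target

**Total step count:** 3. **Longest linear sequence:** 3.

**Steps most likely to fail, most risky first**

Step 3. The risks are three: the ortho-acyloxy group twists the arene and may lower the enantioselectivity, the tiglate alkene may compete for oxidant, and the facial sense has to be confirmed on the model. The fallback sets out from 9, obtained by stopping step 2 after the tigloylation stage and isolating it, and comes back to the route at 12. Compound 9 is submitted to a Sharpless asymmetric epoxidation directed by its free allylic alcohol: Ti(OiPr)4 (1.1 equiv), L-(+)-diisopropyl tartrate (1.3 equiv; the tartrate that turns allyl alcohol into (S)-glycidol), anhydrous tert-butyl hydroperoxide (2 equiv), 4 Å molecular sieves, CH2Cl2, −25 °C. This gives 5-(hydroxymethyl)-2-[(2S)-2-(hydroxymethyl)oxiran-2-yl]phenyl (E)-2-methylbut-2-enoate F1. Its S descriptor corresponds to the same spatial arrangement as R in the target, because esterification reverses the priority of the two CH2O arms. Both primary alcohols of F1 are then esterified with 7 (2.6 equiv), pyridine and DMAP (0.1 equiv) in CH2Cl2 at 0 °C, which gives 12 directly.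

Step 1. The risks are sluggish borylation of the unprotected ortho-bromophenol and protodeboronation of the ortho-hydroxyaryl boronate 4 under the aqueous base of the second stage. The fallback sets out from 1 and 2 and comes back at 5, with boron moved to the three-carbon partner. Propargyl alcohol (C#CCO) is protoborated with 2 under N-heterocyclic carbene–copper catalysis (CuCl 5 mol%, 1,3-dimesitylimidazolinium chloride 5 mol%, NaOtBu 20 mol%, MeOH 2 equiv, THF, −50 °C → rt). The N-aryl carbene and the propargylic oxygen direct boron to the internal carbon, giving 2-(4,4,5,5-tetramethyl-1,3,2-dioxaborolan-2-yl)prop-2-en-1-ol F2. This isolable alkenylboronate is coupled with 1 (Pd(OAc)2 2 mol%, SPhos 4 mol%, K3PO4 3 equiv, dioxane/water, 80 °C) to give 5.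

Step 2. The risks are incomplete discrimination between the phenoxide and the primary alcohols in the first stage, and phenol-to-alcohol acyl migration before the alcohols are capped. The fallback sets out from 5 and comes back at 10, with the acylation order reversed and an enzyme providing the chemoselectivity. Immobilised Candida antarctica lipase B (Novozym 435) with 7 (3 equiv) in MTBE at 30 °C acylates only the two aliphatic primary alcohols and leaves the phenol free, giving 2-[2-hydroxy-4-[(isobutyryloxy)methyl]phenyl]prop-2-en-1-yl 2-methylpropanoate F3. After filtration and a bicarbonate wash, F3 is esterified at the phenol with tiglic acid (C/C=C(\C)C(=O)O), EDC·HCl and DMAP in CH2Cl2 at rt to give 10.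

**Further compounds**
F1 | step 3 | 5-(hydroxymethyl)-2-[(2S)-2-(hydroxymethyl)oxiran-2-yl]phenyl (E)-2-methylbut-2-enoate | C/C=C(\C)C(=O)Oc1cc(CO)ccc1[C@]1(CO)CO1
F2 | step 1 | 2-(4,4,5,5-tetramethyl-1,3,2-dioxaborolan-2-yl)prop-2-en-1-ol | C=C(CO)B1OC(C)(C)C(C)(C)O1
F3 | step 2 | 2-[2-hydroxy-4-[(isobutyryloxy)methyl]phenyl]prop-2-en-1-yl 2-methylpropanoate | CC(C)C(=O)OCc1ccc(C(=C)COC(=O)C(C)C)c(O)c1
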